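**Plan**
The target has no stereocentre. Its interflavone bond joins C3' of the genkwanin unit (ortho to the 4'-OH) to C6 of the apigenin unit (ortho to the 5-OH).
The retrosynthesis first re-bridges these two oxygens with one CH2 group and masks the other phenols as benzyl ethers. It then cuts the C3'–C6 biaryl bond, back to a 3'-bromide held next to the C6–H by the O–CH2–O bridge.
Next the two C–O bonds of the bridge are cut, giving an aryl chloromethyl ether and the 5-OH of 7,4'-di-O-benzylapigenin. Last, the pyranone ring of the bromoflavone is cut at O1–C2 and C2–C3, via a chalcone, to an acetophenone and 3-bromo-4-hydroxybenzaldehyde.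
Forward order: pyranone ring of the genkwanin unit (Claisen–Schmidt, then I2/DMSO), acetal tether, seven-membered dibenzo[d,f][1,3]dioxepine ring by intramolecular direct arylation, then one-pot removal of the bridge and the benzyl groups.
Stereochemistry: none to set; the chalcone E-alkene disappears on oxidation and the biaryl axis of the target rotates freely.

Key step: step 7

Remark: the two halves are called the genkwanin unit (5-hydroxy-7-methoxyflavone part) and the apigenin unit (5,7-dihydroxyflavone part), each with ordinary flavone locants. The chloromethyl ether 9 is assumed to be used crude, without purification.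

**Step 1**
Reactants: 1 2',6'-dihydroxy-4'-methoxyacetophenone
Product: 2 2'-benzyloxy-6'-hydroxy-4'-methoxyacetophenone
Conditions: BnBr (1.05 equiv), K2CO3, acetone, reflux
Reagents that add atoms: benzyl bromide, BrCc1ccccc1
Why: Williamson etherification of one of two equivalent phenols; after the first benzylation the remaining OH is locked in a hydrogen bond to the acetyl carbonyl and should resist a second alkylation under these mild conditions.

**Step 2**
Reactants: 2 2'-benzyloxy-6'-hydroxy-4'-methoxyacetophenone; 3 3-bromo-4-hydroxybenzaldehyde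
Product: 4 (E)-2'-benzyloxy-3-bromo-4,6'-dihydroxy-4'-methoxychalcone
Conditions: KOH (50% aq.), EtOH, rt to 50 °C; then aq. HCl
Reagents that add atoms: none
Why: Claisen–Schmidt aldol condensation of the methyl ketone enolate with the aldehyde and E1cB loss of water should give the conjugated E-enone under thermodynamic control, the excess hydroxide compensating for the deactivated phenoxide form of the aldehyde.

**Step 3**
Reactants: 4 (E)-2'-benzyloxy-3-bromo-4,6'-dihydroxy-4'-methoxychalcone
Product: 5 5-O-benzyl-3'-bromogenkwanin (5-benzyloxy-2-(3-bromo-4-hydroxyphenyl)-7-methoxy-4H-chromen-4-one)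
Conditions: I2 (10 mol%), DMSO, 120 °C
Reagents that add atoms: none
Why: iodine-catalysed oxidative cyclisation of a 2'-hydroxychalcone, in which oxa-Michael closure to the flavanone, α-iodination and loss of HI give the flavone while DMSO reoxidises HI to I2; any flavanone carried over from step 2 converges on the same product.

**Step 4**
Reactants: 5 5-O-benzyl-3'-bromogenkwanin
Product: 6 5-O-benzyl-3'-bromo-4'-O-(methylsulfanylmethyl)genkwanin
Conditions: NaH, ClCH2SMe, NaI (cat.), DMF, 0 °C to rt
Reagents that add atoms: chloromethyl methyl sulfide, CSCCl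
Why: Williamson-type O-alkylation of the only free phenol to its methylthiomethyl ether, with Finkelstein exchange by iodide activating the chloride.

**Step 5**
Reactants: 7 apigenin
Product: 8 7,4'-di-O-benzylapigenin
Conditions: BnBr (2.1 equiv), K2CO3, DMF, rt
Reagents that add atoms: benzyl bromide, BrCc1ccccc1
Why: Williamson etherification of the two acidic, non-chelated phenols; the 5-OH, hydrogen-bonded to the C4 carbonyl, is the least nucleophilic and should stay free with a carbonate base at room temperature.

**Step 6**
Reactants: 6 5-O-benzyl-3'-bromo-4'-O-(methylsulfanylmethyl)genkwanin; 8 7,4'-di-O-benzylapigenin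
Product: 10 acetal-bridged 3'-bromo bis-flavone (O–CH2–O link from the 4'-oxygen of the 5-O-benzyl-3'-bromogenkwanin unit to the 5-oxygen of the 7,4'-di-O-benzylapigenin unit), via aryl chloromethyl ether 9 (not isolated)
Conditions: SO2Cl2 (1.0 equiv), cyclohexene, CH2Cl2, 0 °C; evaporate; then 8, NaH, DMF, 0 °C to rt
Reagents that add atoms: none
Why: S-chlorination of the thioether and Pummerer-type fragmentation of the chlorosulfonium ion should give the aryl chloromethyl ether (cyclohexene trapping MeSCl), and this α-chloro ether then O-alkylates the sodium 5-phenoxide of 8 in the way chloromethyl methyl ether protects 5-hydroxyflavones.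

**Step 7**
Reactants: 10 acetal-bridged 3'-bromo bis-flavone
Product: 11 dioxepine-bridged tri-O-benzyl biflavone (C3' of the genkwanin unit bonded to C6 of the apigenin unit; the 4'-oxygen and the 5-oxygen joined by CH2 in a dibenzo[d,f][1,3]dioxepine ring)
Conditions: Pd(OAc)2 (10 mol%), PCy3·HBF4 (20 mol%), PivOH (30 mol%), K2CO3 (3 equiv), DMA, 110 °C, Ar
Reagents that add atoms: none
Why: Zerovalent palladium formed in situ from Pd(OAc)2 and PCy3 should insert into the C3'–Br bond, bromide is exchanged for pivalate, and pivalate-assisted concerted metalation–deprotonation of the C6–H of the apigenin unit gives an eight-membered diaryl palladacycle of divalent palladium, from which C–C reductive elimination forms the C3'–C6 bond. The closest known reaction type is the intramolecular direct arylation of tethered aryl bromides under Pd(OAc)2/PCy3/pivalate/carbonate conditions, including diaryl systems linked through two oxygens that close seven-membered rings on the way to 2,2'-biphenols. The seven-membered dibenzo-1,3-dioxepine ring closes by biaryl C–C bond formation, the O–CH2–O bridge being in place beforehand. No stereocentre is created and the biaryl axis needs no control. The step needs C6 over C8 selectivity in the apigenin unit, and the tether secures it because it hangs from the 5-oxygen, whose only ortho C–H is C6 (the other ortho carbon is the ring-fusion atom C4a), so C8 and every benzyl C–H lie beyond the reach of the arylpalladium centre. The C6–H sits between two oxygens on an electron-rich ring, which should make it acidic enough for carboxylate-assisted cleavage and nucleophilic enough for palladation.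

**Step 8**
Reactants: 11 dioxepine-bridged tri-O-benzyl biflavone
Product: 12 target biflavone 3'-(apigenin-6-yl)genkwanin (robustaflavone 7-methyl ether)
Conditions: BCl3 (1 M in CH2Cl2, excess), C6HMe5, CH2Cl2, −78 °C to 0 °C; then MeOH, aq. HCl
Reagents that add atoms: none
Why: BCl3-mediated ether cleavage should remove the three benzyl groups (pentamethylbenzene trapping the benzyl cations) and open the formaldehyde acetal as it opens methoxymethyl and methylenedioxy ethers, helped by chelation at the two peri-carbonyl 5-oxygens, while the non-chelated 7-OMe is inert to BCl3 at low temperature.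

**Compound list**
1 | 2',6'-dihydroxy-4'-methoxyacetophenone | CC(=O)c1c(O)cc(OC)cc1O | starting material
2 | 2'-benzyloxy-6'-hydroxy-4'-methoxyacetophenone | CC(=O)c1c(O)cc(OC)cc1OCc1ccccc1 | intermediate
3 | 3-bromo-4-hydroxybenzaldehyde | O=Cc1ccc(O)c(Br)c1 | starting material
4 | (E)-2'-benzyloxy-3-bromo-4,6'-dihydroxy-4'-methoxychalcone | COc1cc(O)c(C(=O)/C=C/c2ccc(O)c(Br)c2)c(OCc2ccccc2)c1 | intermediate
5 | 5-O-benzyl-3'-bromogenkwanin | COc1cc(OCc2ccccc2)c2c(=O)cc(-c3ccc(O)c(Br)c3)oc2c1 | intermediate
6 | 5-O-benzyl-3'-bromo-4'-O-(methylsulfanylmethyl)genkwanin | COc1cc(OCc2ccccc2)c2c(=O)cc(-c3ccc(OCSC)c(Br)c3)oc2c1 | intermediate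
7 | apigenin | O=c1cc(-c2ccc(O)cc2)oc2cc(O)cc(O)c12 | starting material
8 | 7,4'-di-O-benzylapigenin | O=c1cc(-c2ccc(OCc3ccccc3)cc2)oc2cc(OCc3ccccc3)cc(O)c12 | intermediate
9 | 5-O-benzyl-3'-bromo-4'-O-(chloromethyl)genkwanin (formed in the flask, not isolated) | COc1cc(OCc2ccccc2)c2c(=O)cc(-c3ccc(OCCl)c(Br)c3)oc2c1 | intermediate
10 | acetal-bridged 3'-bromo bis-flavone (4'-O–CH2–O-5 link between the 5-O-benzyl-3'-bromogenkwanin unit and the 7,4'-di-O-benzylapigenin unit) | COc1cc(OCc2ccccc2)c2c(=O)cc(-c3ccc(OCOc4cc(OCc5ccccc5)cc5oc(-c6ccc(OCc7ccccc7)cc6)cc(=O)c45)c(Br)c3)oc2c1 | intermediate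
11 | dioxepine-bridged tri-O-benzyl biflavone (C3'–C6 biaryl, 4'-O–CH2–O-5 bridge) | COc1cc(OCc2ccccc2)c2c(=O)cc(-c3ccc4OCOc5c(-c4c3)c(OCc3ccccc3)cc3oc(-c4ccc(OCc6ccccc6)cc4)cc(=O)c53)oc2c1 | intermediate
12 | 6-[2-hydroxy-5-(5-hydroxy-7-methoxy-4-oxo-4H-chromen-2-yl)phenyl]-5,7-dihydroxy-2-(4-hydroxyphenyl)-4H-chromen-4-one (robustaflavone 7-methyl ether) | COc1cc(O)c2c(=O)cc(-c3ccc(O)c(-c4c(O)cc5oc(-c6ccc(O)cc6)cc(=O)c5c4O)c3)oc2c1 | target

**Step count**
Total: 8 steps. Longest linear sequence: 7 steps (steps 1, 2, 3, 4, 6, 7, 8); step 5 is a one-step side branch.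

**Steps most likely to fail**

Step 7. After oxidative addition, protodebromination may outrun C–H cleavage at the doubly ortho-flanked C6, or carbonate and pivalate may open the aryloxymethyl link at 110 °C. The fallback replaces C–H functionalisation by reductive coupling of two carbon–halogen bonds. It sets out from 8: NIS in DMF at rt is expected to iodinate ortho to the free, chelated 5-OH and give 7,4'-di-O-benzyl-6-iodoapigenin F1. Its sodium salt (NaH, DMF) is alkylated with chloromethyl ether 9, made as in step 6, to give the bromo-iodo acetal-bridged bis-flavone F2. A Stille–Kelly ring closure (Pd(PPh3)4, Me3SnSnMe3, 1,4-dioxane, reflux) then stannylates the C–I bond and couples it intramolecularly with the C3'–Br bond. The route is rejoined at 11.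

Step 6. Hydrolysis or decomposition of the chloromethyl ether 9 may compete with the slow O-alkylation by the hydrogen-bonded, peri-hindered 5-phenoxide of 8. The fallback reverses the roles of the two partners. From 8, the chelated phenol is forced onto a small electrophile used in excess (NaH, ClCH2SMe, NaI, DMF, 50 °C) to give 7,4'-di-O-benzyl-5-O-(methylsulfanylmethyl)apigenin F3. SO2Cl2 and cyclohexene in CH2Cl2 at 0 °C convert it into 7,4'-di-O-benzyl-5-O-(chloromethyl)apigenin F4, used crude. F4 is captured by the unhindered, far more nucleophilic 4'-phenoxide of 5 (Cs2CO3, DMF, rt). The route is rejoined at 10.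

Step 8. Benzyl cations or the formaldehyde-derived oxocarbenium ion may alkylate the electron-rich A rings (C-benzylation, methylene bridging), the acetal may open incompletely, or the 7-OMe may be lost on prolonged exposure to the Lewis acid. The fallback separates the two deprotections and avoids free carbocations. From 11, hydrogenolysis (H2, Pd/C, THF–MeOH, rt) removes the three benzyl groups to give the dioxepine-bridged 7-O-methyl biflavone triol F5. Acid transacetalisation (conc. HCl, MeOH–1,4-dioxane, 60 °C) then releases the two bridged phenols, the bridge carbon leaving as dimethoxymethane. The route is rejoined at 12.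

**Further compounds**
F1 | step 7 | 7,4'-di-O-benzyl-6-iodoapigenin | O=c1cc(-c2ccc(OCc3ccccc3)cc2)oc2cc(OCc3ccccc3)c(I)c(O)c12
F2 | step 7 | bromo-iodo acetal-bridged bis-flavone (as 10, with iodine at C6 of the apigenin unit) | COc1cc(OCc2ccccc2)c2c(=O)cc(-c3ccc(OCOc4c(I)c(OCc5ccccc5)cc5oc(-c6ccc(OCc7ccccc7)cc6)cc(=O)c45)c(Br)c3)oc2c1
F3 | step 6 | 7,4'-di-O-benzyl-5-O-(methylsulfanylmethyl)apigenin | O=c1cc(-c2ccc(OCc3ccccc3)cc2)oc2cc(OCc3ccccc3)cc(OCSC)c12
F4 | step 6 | 7,4'-di-O-benzyl-5-O-(chloromethyl)apigenin | O=c1cc(-c2ccc(OCc3ccccc3)cc2)oc2cc(OCc3ccccc3)cc(OCCl)c12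
F5 | step 8 | dioxepine-bridged 7-O-methyl biflavone triol (as 11, with the three benzyl groups replaced by hydrogen) | COc1cc(O)c2c(=O)cc(-c3ccc4OCOc5c(-c4c3)c(O)cc3oc(-c4ccc(O)cc4)cc(=O)c53)oc2c1
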